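**Plan**
- Numbering: the caryophyllane carbons are C1–C15. C1/C9 are the ring fusion, C4 bears Me and O, C5 bears H and C1′H2, and C8 bears =CH2. Ring C is the pyran O/C4/C5/C1′/C2′/C3′. Ring D runs C2′(–C1′)=C3′(–O)–C4′Me2–C5′(=O)–C6′(acyl)=C7′(OH).
- Cuts: first C6′–C(=O)iPr (late C-acylation), then C4′–C5′ of ring D, then C5′–C6′ and C7′–C2′ ([2+2]), and last C4–O and C5–C1′ (hetero-Diels–Alder).
- Enabling feature: ring D is a 6,6-dimethylcyclohexa-2,4-dienone (C5′=O, C6′=C7′, C2′=C3′, quaternary C4′) with oxygen on C3′, C5′ and C7′. It is therefore the closed valence isomer of a dienylketene. That ketene is the opened form of a 3-alkoxy-4-alkenylcyclobutenone spiro-joined to ring C at C2′. The two methyl groups on C4′ block aromatisation.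
- Forward order: ring C comes first (caryophyllene plus a methylene β-keto ester). A four-membered ring C5′/C6′/C7′/C2′ follows (vinylketene plus ethoxyacetylene), with the isopropyl group becoming the C3′=C4′Me2 arm. Strain-driven expansion of that ring by C3′ and C4′ then gives ring D, followed by de-ethylation and acylation.
- Stereochemistry: C1 (R) and C9 (S) are bought with (−)-β-caryophyllene. C4 (S) and C5 (R) come from suprafacial addition to the E alkene, and the face isomers are separated in step 1. The spiro centre is transient.

Key step: step 4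

Assumption: the target is one enol tautomer of a β-triketone; the tautomers interconvert freely, and the drawn form stands for the compound.

**Step 1**
Reactants: 1 (−)-β-caryophyllene; 2 methyl 4-methyl-3-oxopentanoate; 3 paraformaldehyde (reacts as formaldehyde)
Product: 5 methyl pyranocaryophyllane carboxylate (1R,4S,5R,9S), via oxadiene 4 (not isolated)
Conditions: 1 (3 equiv), (CH2O)n, ethylenediammonium diacetate (10 mol %), 4 Å MS, toluene, 80 °C, slow addition of 2; chromatography (AgNO3-doped SiO2 if needed) to remove the (4R,5S) face isomer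
Reagents that add atoms: none
Why: Domino Knoevenagel–hetero-Diels–Alder reaction: 2 and formaldehyde condense to the 1-oxadiene 4 (methylene carbon, C2′, ketone C3′=O), which adds with inverse electron demand only to the strained E-configured C4=C5 bond of 1, oxygen going to the more substituted C4, in a suprafacial manner that turns the E geometry into the C4/C5 relative configuration, while the absolute sense (4S,5R) requires attack on the alkene face opposite to the one that carries oxygen in natural (4R,5R)-caryophyllene oxide, a face that ring flipping of 1 also exposes but that may well be the less used one, so the face isomers are separated here on the cheapest material of the route.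

**Step 2**
Reactants: 5 methyl pyranocaryophyllane carboxylate
Product: 6 potassium pyranocaryophyllane carboxylate (1R,4S,5R,9S)
Conditions: KOSiMe3, THF, 40 °C; evaporate, triturate with Et2O
Reagents that add atoms: potassium trimethylsilanolate, C[Si](C)(C)[O-].[K+]
Why: Anhydrous cleavage of a methyl ester with potassium trimethylsilanolate delivers the carboxylate salt directly, so the acid-labile tertiary alkyl–oxygen bond at C4 (a vinylogous tert-alkyl carbonate) and the exocyclic alkene never meet acid and no stereocentre is touched.

**Step 3**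
Reactants: 6 potassium pyranocaryophyllane carboxylate; 7 ethoxyacetylene
Product: 10 spirocyclobutenone (1R,4S,5R,9S; both C2′ epimers), via acid chloride 8 (not isolated), via vinylketene 9 (not isolated)
Conditions: (COCl)2, CH2Cl2, 0 °C, evaporate; 7 (5 equiv), Et3N (syringe pump), CH2Cl2, 40 °C; Et3N-deactivated SiO2
Reagents that add atoms: oxalyl chloride, O=C(Cl)C(=O)Cl (its chlorine stays only in intermediate 8)
Why: Neutral conversion of a carboxylate salt into the acid chloride, 1,4-dehydrochlorination of this α,β-unsaturated acid chloride through its only γ-hydrogen (the isopropyl methine, which thereby becomes the C3′=C4′Me2 arm) and regioselective ketene–alkoxyalkyne [2+2] cycloaddition, the nucleophilic CH terminus of 7 bonding to the ketene carbonyl carbon as in the first stage of the Danheiser benzannulation, should give the 3-ethoxycyclobutenone; the spiro centre C2′ forms without control and is erased in step 4.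

**Step 4**
Reactants: 10 spirocyclobutenone
Product: 12 ring D ethoxydienone (1R,4S,5R,9S), via dienylketene 11 (not isolated)
Conditions: toluene (0.01 M), 110 °C, Ar, base-washed glassware
Reagents that add atoms: none
Why: Heat opens the strained four-membered ring of 10 by conrotatory 4π electrocyclic cleavage of its C5′–C2′ bond to dienylketene 11, whose ketene carbon C5′ then bonds to the isopropylidene carbon C4′ in a disrotatory 6π electrocyclisation, so that the ring C5′–C6′–C7′–C2′ takes up C3′ and C4′ and becomes the six-membered ring D (net 1,3-acyl shift, expansion by two atoms). The closest known reaction type is the thermal ring expansion of 4-alkenylcyclobutenones (last stage of the Danheiser benzannulation, Moore rearrangement), and closure onto a fully substituted terminus is the thermal reverse of the Barton–Quinkert opening of 6,6-disubstituted cyclohexa-2,4-dienones. Ring D is the only ring closed, in the 6π electrocyclic mode with all six atoms sp2 or sp in 11, and because C4′ carries two methyl groups the product cannot enolise to a phenol and stays at the dienone level of the target. No stereocentre is created: the uncontrolled spiro centre C2′ becomes sp2, and C1, C4, C5 and C9 are remote from the reacting π system and not epimerisable. The step needs the ketene arm to end up cis to C3′ and closure to outrun capture of the ketene; the 4π opening is reversible, so the unproductive isomer returns to 10 while only the productive one is drained, ring C holds the C7′=C2′ and C3′=C4′ bonds s-cis and close, and dilute, dry, aprotic, acid-free conditions remove nucleophiles and protect the exocyclic enol ether. Relief of cyclobutenone strain and the gain of a doubly vinylogous ester make the overall change irreversible.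

**Step 5**
Reactants: 12 ring D ethoxydienone
Product: 14 desacyl enol (1R,4S,5R,9S), via potassium enolate 13 (not isolated)
Conditions: KOH, EtOH/H2O, 70 °C; cold aq KHSO4 to pH 4, rapid extraction
Reagents that add atoms: potassium hydroxide, [K+].[OH-]
Why: Saponification of a 3-alkoxyenone by addition–elimination of hydroxide at the vinylogous ester carbon C7′ expels ethoxide, whereas C3′ is shielded by the quaternary C4′ and its tertiary alkoxy group, the delocalised enolate 13 resists further attack, and the basic medium spares the tertiary ether and the exocyclic alkene.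

**Step 6**
Reactants: 14 desacyl enol; 15 isobutyric acid
Product: 17 target CNP0497637.1 (1R,4S,5R,9S), via enol isobutyrate 16 (not isolated)
Conditions: DCC, DMAP (30 mol %), CH2Cl2, 0 °C to rt
Reagents that add atoms: none
Why: Steglich O-acylation of the enol followed by DMAP-catalysed O-to-C acyl migration, the standard entry to 2-acylcyclohexane-1,3-diones, places the isobutyryl group on C6′, the only carbon flanked by both carbonyl groups, and the chelated enol triketone is the thermodynamic sink.

**Compound list**
1 | (−)-β-caryophyllene, (1R,4E,9S)-4,11,11-trimethyl-8-methylidenebicyclo[7.2.0]undec-4-ene | C=C1CC/C=C(\C)CC[C@@H]2[C@@H]1CC2(C)C | starting material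
2 | methyl 4-methyl-3-oxopentanoate (methyl isobutyrylacetate) | COC(=O)CC(=O)C(C)C | starting material
3 | paraformaldehyde, written as its monomer formaldehyde | C=O | starting material
4 | methyl 4-methyl-2-methylidene-3-oxopentanoate (1-oxadiene) | COC(=O)C(=C)C(=O)C(C)C | intermediate
5 | methyl 2-isopropyl-5,6-dihydro-4H-pyran-3-carboxylate fused to the caryophyllane at C4 (O and Me, S) and C5 (H, R); C1 R, C9 S, C8 methylidene kept | C=C1CC[C@@H]2CC(C(=O)OC)=C(C(C)C)O[C@@]2(C)CC[C@@H]2[C@@H]1CC2(C)C | intermediate
6 | potassium salt of the acid of 5 (1R,4S,5R,9S) | C=C1CC[C@@H]2CC(C(=O)[O-])=C(C(C)C)O[C@@]2(C)CC[C@@H]2[C@@H]1CC2(C)C.[K+] | intermediate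
7 | ethoxyacetylene | C#COCC | starting material
8 | acid chloride of 6 (1R,4S,5R,9S) | C=C1CC[C@@H]2CC(C(=O)Cl)=C(C(C)C)O[C@@]2(C)CC[C@@H]2[C@@H]1CC2(C)C | intermediate
9 | vinylketene: ring C with C2′=C=O and C3′=CMe2 both exocyclic (1R,4S,5R,9S) | C=C1CC[C@@H]2CC(=C=O)C(=C(C)C)O[C@@]2(C)CC[C@@H]2[C@@H]1CC2(C)C | intermediate
10 | spirocyclobutenone: C2′ is C4 of a 3-ethoxycyclobut-2-en-1-one and a ring C atom, C3′ bears the isopropylidene (1R,4S,5R,9S, C2′ unassigned) | C=C1CC[C@@H]2CC3(C(=O)C=C3OCC)C(=C(C)C)O[C@@]2(C)CC[C@@H]2[C@@H]1CC2(C)C | intermediate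
11 | dienylketene: C2′=C7′(OEt)–C6′H=C5′=O with the ketene arm cis to C3′ (1R,4S,5R,9S) | C=C1CC[C@@H]2C/C(=C(/C=C=O)OCC)C(=C(C)C)O[C@@]2(C)CC[C@@H]2[C@@H]1CC2(C)C | intermediate
12 | 7′-O-ethyl-6′-desacyl target (ring D ethoxydienone, 1R,4S,5R,9S) | C=C1CC[C@@H]2CC3=C(O[C@@]2(C)CC[C@@H]2[C@@H]1CC2(C)C)C(C)(C)C(=O)C=C3OCC | intermediate
13 | potassium enolate of 14 | C=C1CC[C@@H]2CC3=C(O[C@@]2(C)CC[C@@H]2[C@@H]1CC2(C)C)C(C)(C)C(=O)C=C3[O-].[K+] | intermediate
14 | 6′-desacyl target (enol of the β-diketone, 1R,4S,5R,9S) | C=C1CC[C@@H]2CC3=C(O[C@@]2(C)CC[C@@H]2[C@@H]1CC2(C)C)C(C)(C)C(=O)C=C3O | intermediate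
15 | isobutyric acid | CC(C)C(=O)O | starting material
16 | 7′-O-isobutyrate of 14 | C=C1CC[C@@H]2CC3=C(O[C@@]2(C)CC[C@@H]2[C@@H]1CC2(C)C)C(C)(C)C(=O)C=C3OC(=O)C(C)C | intermediate
17 | CNP0497637.1 (1R,4S,5R,9S) | C=C1CC[C@@H]2CC3=C(O[C@@]2(C)CC[C@@H]2[C@@H]1CC2(C)C)C(C)(C)C(=O)C(C(=O)C(C)C)=C3O | target

Total step count: 6. Longest linear sequence: 6 steps (1 or 2 to 17).

**Steps most likely to fail**

**Step 1.**
- What may go wrong: facial selectivity on the flexible nine-membered ring may be poor, since the wanted face is not the one favoured in epoxidation of 1. The oxadiene may also be lost through Michael addition of unreacted 2 or through self-dimerisation.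
- Fallback: it sets out from 2 and comes back at 4 (hence 5). The oxadiene is no longer formed by a reversible condensation beside its own nucleophilic precursor.
- Route: 2 is C-methylated (MeI, K2CO3, acetone) to methyl 2,4-dimethyl-3-oxopentanoate F1. This is selenenylated (NaH, PhSeCl, THF) to methyl 2,4-dimethyl-3-oxo-2-(phenylselanyl)pentanoate F2. Oxidation (H2O2, CH2Cl2, 0 °C) gives methyl 2,4-dimethyl-3-oxo-2-(phenylseleninyl)pentanoate F3.
- Release and use of 4: syn elimination of F3 can only take a hydrogen of the α-methyl group, so it releases 4 irreversibly below room temperature. The washed, cold solution of 4 is added to excess 1, so the cycloaddition runs at 0–25 °C with the loss channels closed. This much lower temperature gives the best chance of a different face ratio. The face isomers are separated as before.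

**Step 3.**
- What may go wrong: removal of the hindered tertiary γ-hydrogen may be slow. The acid chloride could then decay, or the ketene could be released too slowly and dimerise.
- Fallback: it sets out from 6 and comes back at 9 (hence 10). The difficult C–H removal is moved to a strong-base step.
- Route: 6 with LDA (THF/DMPU, −78 to 0 °C) gives the lithium potassium dienediolate F4. Kinetic α-protonation (AcOH, −78 °C; deconjugative protonation of an extended enolate) gives the 2-isopropylidenetetrahydropyran-3-carboxylic acid F5, which is used at once.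
- Return to the route: 1-chloro-N,N,2-trimethylprop-1-en-1-amine converts F5 under neutral conditions into the deconjugated acid chloride F6. Its doubly activated α-hydrogen is removed by Et3N at −20 °C in an ordinary 1,2-dehydrochlorination, in the presence of 7.

**Step 4.**
- What may go wrong: the ketene may be captured before closure. The exocyclic enol ether may be protonated or hydrolysed. The required temperature may be one at which the terpene part degrades.
- Fallback: it sets out from 7 and comes back at 17. The same ring expansion is carried out first on a small, robust cyclobutenone, and the terpene is joined last.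
- Building ring D: isobutyryl chloride, Et3N and 1-ethoxyprop-1-yne give, by ketene–alkyne [2+2] cycloaddition, 3-ethoxy-2,4,4-trimethylcyclobut-2-en-1-one F7. Opening of F7 (Pyrex-filtered irradiation at rt, or heat) in the presence of 7 gives 3-ethoxy-4-(1-ethoxy-2-methylprop-1-en-1-yl)-4-methylcyclobut-2-en-1-one F8. At 80–110 °C, F8 expands by the same 4π/6π sequence to 3,5-diethoxy-4,6,6-trimethylcyclohexa-2,4-dien-1-one F9.
- Finishing ring D: KOH in aqueous EtOH gives 2,2,4-trimethylcyclohexane-1,3,5-trione F10. Treatment with 15, DCC and DMAP gives 3,5-dihydroxy-4,6,6-trimethyl-2-(2-methylpropanoyl)cyclohexa-2,4-dien-1-one F11.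
- Union with the terpene: oxidation of F11 with Ag2O/TEMPO in the presence of 1 gives 5-hydroxy-2,2-dimethyl-6-methylidene-4-(2-methylpropanoyl)cyclohex-4-ene-1,3-dione F12. F12 adds to C4=C5 of 1 in a hetero-Diels–Alder reaction, and the face isomers are separated at that stage.

**Further compounds**
F1 | step 1 | methyl 2,4-dimethyl-3-oxopentanoate (racemic) | COC(=O)C(C)C(=O)C(C)C
F2 | step 1 | methyl 2,4-dimethyl-3-oxo-2-(phenylselanyl)pentanoate (racemic) | COC(=O)C(C)([Se]c1ccccc1)C(=O)C(C)C
F3 | step 1 | methyl 2,4-dimethyl-3-oxo-2-(phenylseleninyl)pentanoate | COC(=O)C(C)([Se](=O)c1ccccc1)C(=O)C(C)C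
F4 | step 3 | lithium potassium dienediolate of 6 (1R,4S,5R,9S) | C=C1CC[C@@H]2CC(=C([O-])[O-])C(=C(C)C)O[C@@]2(C)CC[C@@H]2[C@@H]1CC2(C)C.[Li+].[K+]
F5 | step 3 | 2-isopropylidenetetrahydropyran-3-carboxylic acid fused to the caryophyllane (1R,4S,5R,9S, C2′ unassigned) | C=C1CC[C@@H]2CC(C(=O)O)C(=C(C)C)O[C@@]2(C)CC[C@@H]2[C@@H]1CC2(C)C
F6 | step 3 | acid chloride of F5 | C=C1CC[C@@H]2CC(C(=O)Cl)C(=C(C)C)O[C@@]2(C)CC[C@@H]2[C@@H]1CC2(C)C
F7 | step 4 | 3-ethoxy-2,4,4-trimethylcyclobut-2-en-1-one | CCOC1=C(C)C(=O)C1(C)C
F8 | step 4 | 3-ethoxy-4-(1-ethoxy-2-methylprop-1-en-1-yl)-4-methylcyclobut-2-en-1-one (racemic) | CCOC1=CC(=O)C1(C)C(OCC)=C(C)C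
F9 | step 4 | 3,5-diethoxy-4,6,6-trimethylcyclohexa-2,4-dien-1-one | CCOC1=CC(=O)C(C)(C)C(OCC)=C1C
F10 | step 4 | 2,2,4-trimethylcyclohexane-1,3,5-trione | CC1C(=O)CC(=O)C(C)(C)C1=O
F11 | step 4 | 3,5-dihydroxy-4,6,6-trimethyl-2-(2-methylpropanoyl)cyclohexa-2,4-dien-1-one | CC1=C(O)C(C)(C)C(=O)C(C(=O)C(C)C)=C1O
F12 | step 4 | 5-hydroxy-2,2-dimethyl-6-methylidene-4-(2-methylpropanoyl)cyclohex-4-ene-1,3-dione | C=C1C(=O)C(C)(C)C(=O)C(C(=O)C(C)C)=C1O
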